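**Plan**
- The target is read as epicatechin-(4β→6)-epicatechin-(4β→8)-epicatechin-(4β→6)-epicatechin (units 1–4 from the top). In each C6-linked unit (2 and 4), O1 is the phloroglucinol oxygen para to C6, and the two ring A carbons ortho to it (C4a and C8) are equivalent before ring C exists. Ring C can therefore be built on a symmetric 4-aryl group with no 6/8 ambiguity.
- Retrosynthesis: remove benzyl and silyl groups; cut ring C of unit 4 at C4–C4a (epoxy-arene closure) and at O1–C2 (aryl ether); cut the unit 2 C4–unit 3 C8 bond; cut ring C of unit 2 in the same two places; cut both C4–aryl bonds back to phloroglucinol and C4-activated epicatechin.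
- Forward: protected epicatechin is C4-activated and joined to phloroglucinol, and the aryl triol is differentiated (para pivalate, ortho benzyl ethers). One portion is taken on to the unit 1–unit 2 dimer (ring C of unit 2 closed), C4-activated and coupled to C8 of the other portion. Ring C of unit 4 is closed last, so that C8 of unit 4 does not yet exist as a competing site during the union.
- Stereochemistry: C2/C3 of units 1 and 3 come from (−)-epicatechin. Every C4 centre is set by attack on the flavan-4-yl cation anti to the 3-oxygen (4β). C2/C3 of units 2 and 4 come from a Sharpless kinetic resolution (L-(+)-DIPT) followed by Mitsunobu inversion.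

Key step: step 17

Assumption: all four units are (2R,3R) and all three interflavan bonds are 3,4-trans (4β), as the SMILES encodes.

**Route**

Step 1
Reactants: 1 (−)-epicatechin
Product: 2 5,7,3',4'-tetra-O-benzyl-(−)-epicatechin
Conditions: BnBr (4.4 equiv), K2CO3, DMF, 0 °C to rt
Reagents that add atoms: benzyl bromide, BrCc1ccccc1
Why: Williamson etherification in which carbonate deprotonates only the four phenols, so the secondary 3-OH stays free and no stereocentre is touched.

Step 2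
Reactants: 2 tetra-O-benzylepicatechin
Product: 3 5,7,3',4'-tetra-O-benzyl-4β-(2-ethoxyethoxy)epicatechin
Conditions: DDQ (2 equiv), 2-ethoxyethanol (5 equiv), CH2Cl2, rt
Reagents that add atoms: 2-ethoxyethanol, CCOCCO
Why: DDQ benzylic oxidation, in which hydride abstraction at C4 gives a cation stabilised by the ring A oxygens and the alcohol adds anti to the neighbouring 3-OH, setting C4 as 4β (3,4-trans).

Step 3
Reactants: 3 4β-(2-ethoxyethoxy) alcohol
Product: 4 5,7,3',4'-tetra-O-benzyl-3-O-TBS-4β-(2-ethoxyethoxy)epicatechin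
Conditions: TBSCl, imidazole, DMF, rt to 40 °C
Reagents that add atoms: tert-butyldimethylsilyl chloride, CC(C)(C)[Si](C)(C)Cl
Why: Silyl ether formation under imidazole-buffered conditions, which should leave the acid-sensitive C4 ether intact.

Step 4
Reactants: 4 C4-activated monomer; 5 phloroglucinol
Product: 6 5,7,3',4'-tetra-O-benzyl-3-O-TBS-4β-(2,4,6-trihydroxyphenyl)epicatechin
Conditions: 5 (5 equiv), BF3·OEt2 (0.3 equiv), THF/CH2Cl2, −20 to 0 °C
Reagents that add atoms: none
Why: Friedel–Crafts arylation of the flavan-4-yl cation, in which phloroglucinol (three identical CH positions) attacks trans to the 3-O-silyl group to set C4 as 4β, the excess of 5 suppressing double alkylation.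

Step 5
Reactants: 6 aryl triol
Product: 7 5,7,3',4'-tetra-O-benzyl-3-O-TBS-4β-[2,6-dihydroxy-4-(pivaloyloxy)phenyl]epicatechin
Conditions: PivCl (1.05 equiv), pyridine, CH2Cl2, −40 to 0 °C
Reagents that add atoms: pivaloyl chloride, CC(C)(C)C(=O)Cl
Why: Sterically controlled monoacylation, since the hydroxyl para to the flavan is flanked by two hydrogens whereas each ortho hydroxyl sits beside the crowded C4 substituent, so the bulky acid chloride should take the para oxygen.

Step 6
Reactants: 7 para-pivalate diol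
Product: 8 5,7,3',4'-tetra-O-benzyl-3-O-TBS-4β-[2,6-bis(benzyloxy)-4-(pivaloyloxy)phenyl]epicatechin
Conditions: BnBr (3 equiv), K2CO3, DMF, rt
Reagents that add atoms: benzyl bromide, BrCc1ccccc1
Why: Williamson etherification of the two remaining phenols, the hindered aryl pivalate being inert to carbonate in an aprotic medium.

Step 7
Reactants: 8 aryl pivalate
Product: 9 5,7,3',4'-tetra-O-benzyl-3-O-TBS-4β-[2,6-bis(benzyloxy)-4-hydroxyphenyl]epicatechin
Conditions: K2CO3, MeOH/THF, rt to 40 °C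
Reagents that add atoms: none
Why: Base-catalysed methanolysis (transesterification) of the aryl ester, to which benzyl and silyl ethers are inert, frees only the para phenol.

Step 8
Reactants: 10 3,4-bis(benzyloxy)benzaldehyde
Product: 11 rac-1-[3,4-bis(benzyloxy)phenyl]prop-2-en-1-ol
Conditions: CH2=CHMgBr, THF, 0 °C; then H2O
Reagents that add atoms: vinylmagnesium bromide, C=C[Mg]Br
Why: Grignard 1,2-addition to the aldehyde gives the racemic aryl vinyl carbinol needed for resolution.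

Step 9
Reactants: 11 racemic allylic alcohol
Product: 12 (S)-[3,4-bis(benzyloxy)phenyl][(2R)-oxiran-2-yl]methanol
Conditions: Ti(OiPr)4 (0.1 equiv), L-(+)-DIPT (0.15 equiv), t-BuOOH (0.55 equiv), 4 Å MS, CH2Cl2, −20 °C
Reagents that add atoms: tert-butyl hydroperoxide, CC(C)(C)OO
Why: Sharpless kinetic resolution, in which L-(+)-DIPT should epoxidise the (R)-enantiomer of 11 much faster and give the erythro epoxy alcohol, so the tartrate sets the oxirane carbon as (2R) and selects the carbinol configuration named (S) in 12 (the descriptor changes only because the oxirane outranks the aryl group), while unreacted (S)-11 is removed by chromatography.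

Step 10
Reactants: 9 para-phenol; 12 epoxy alcohol
Product: 13 5,7,3',4'-tetra-O-benzyl-3-O-TBS-4β-{2,6-bis(benzyloxy)-4-[(R)-[3,4-bis(benzyloxy)phenyl][(2R)-oxiran-2-yl]methoxy]phenyl}epicatechin
Conditions: PPh3, DIAD, toluene, 0 °C to rt
Reagents that add atoms: none
Why: Mitsunobu etherification, in which the phenol displaces the activated carbinol oxygen by SN2 with inversion, turning the (S) carbinol into the (R) aryl ether (threo to the oxirane, as a 2,3-cis flavan requires), with the electron-withdrawing oxirane beside the benzylic carbon disfavouring ionisation.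

Step 11
Reactants: 13 aryl epoxy ether
Product: 14 [5,7,3',4'-tetra-O-benzyl-3-O-TBS-epicatechin]-(4β→6)-[5,7,3',4'-tetra-O-benzylepicatechin], lower 3-OH free
Conditions: BF3·OEt2 (0.5 equiv), CH2Cl2 (0.005 M), −78 °C
Reagents that add atoms: none
Why: Lewis-acid-promoted epoxy-arene (Friedel–Crafts) cyclisation of an aryl glycidyl-type ether, in which the ring carbon ortho to the ether oxygen opens the oxirane at CH2 (6-endo) and closes ring C of the lower unit with C2 and C3 unchanged, either ortho carbon giving the same C6-linked chroman.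

Step 12
Reactants: 14 dimer with free lower 3-OH
Product: 15 bis-3-O-TBS dimer
Conditions: TBSOTf, 2,6-lutidine, CH2Cl2, 0 °C
Reagents that add atoms: tert-butyldimethylsilyl triflate, CC(C)(C)[Si](C)(C)OS(=O)(=O)C(F)(F)F
Why: Silylation of the hindered secondary alcohol with the silyl triflate under lutidine buffering, which protects the interflavan bond from acid.

Step 13
Reactants: 15 bis-silyl dimer
Product: 16 bis-3-O-TBS dimer bearing 4β-(2-ethoxyethoxy) on the lower unit
Conditions: DDQ (2 equiv), 2-ethoxyethanol (5 equiv), CH2Cl2, rt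
Reagents that add atoms: 2-ethoxyethanol, CCOCCO
Why: DDQ benzylic oxidation as in step 2, where only the lower unit has a C4 methylene (the doubly benzylic C4–H of the upper unit is shielded by its two aryl groups and the silyl ether) and the alcohol adds trans to the 3-O-silyl group (4β).

Step 14
Reactants: 16 dimeric electrophile; 8 aryl pivalate monomer
Product: 17 unit 1–(4β→6)–unit 2–(4β→8)–unit 3 trimer (dodeca-O-benzyl, tris-3-O-TBS) whose unit 3 carries at C4β the 2,6-bis(benzyloxy)-4-(pivaloyloxy)phenyl group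
Conditions: 8 (3 equiv), TMSOTf (0.2 equiv), 4 Å MS, CH2Cl2, −78 to −40 °C
Reagents that add atoms: none
Why: Lewis-acid-catalysed interflavan Friedel–Crafts coupling, in which the C4 cation of the lower unit of 16 is attacked by C8 of 8 (the usual most nucleophilic flavan position) trans to the 3-O-silyl group to set 4β, while the pivaloyloxy group holds back the pendant aryl ring and the excess of 8 outcompetes the free C8 positions of 16.

Step 15
Reactants: 17 trimer aryl pivalate
Product: 18 trimer with the 2,6-bis(benzyloxy)-4-hydroxyphenyl group on unit 3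
Conditions: K2CO3, MeOH/THF, rt to 40 °C
Reagents that add atoms: none
Why: Methanolysis of the aryl pivalate as in step 7, with all ethers and interflavan bonds inert to mild base.

Step 16
Reactants: 18 trimer para-phenol; 12 epoxy alcohol
Product: 19 trimer whose pendant aryl 4-oxygen carries the (R)-[3,4-bis(benzyloxy)phenyl][(2R)-oxiran-2-yl]methyl group
Conditions: PPh3, DIAD, toluene, 0 °C to rt
Reagents that add atoms: none
Why: Mitsunobu etherification as in step 10, in which SN2 inversion at the carbinol carbon of 12 sets the future C2 of unit 4 as (R) next to the (R) oxirane carbon.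

Step 17
Reactants: 19 trimer aryl epoxy ether
Product: 20 hexadeca-O-benzyl tetramer with 3-O-TBS on units 1–3 and free 3-OH on unit 4
Conditions: BF3·OEt2 (0.5 equiv), CH2Cl2 (0.002 M), −78 to −40 °C
Reagents that add atoms: none
Why: BF3 binds the oxirane oxygen, and the ring carbon ortho to the ether oxygen of the 2,6-bis(benzyloxy)-4-alkoxyphenyl group (also ortho and para to the two benzyloxy groups) attacks the terminal CH2 in an SN2-like Friedel–Crafts alkylation, after which the arenium ion loses a proton and work-up leaves the C3 alcohol. The closest known reaction is the Lewis-acid- or fluoroalcohol-promoted epoxy-arene cyclisation of aryl glycidyl ethers to chroman-3-ols, already run in step 11 on a substrate with the same reacting part. Ring C of unit 4 closes in the 6-endo mode, forming C4–C4a and breaking the oxirane C–O bond at the terminal carbon. No stereocentre is created, since C2 and C3 of unit 4 are carried unchanged from 12 as installed in step 16, which fixes the 2,3-cis relationship. The step needs 6-endo over 5-exo opening and a single ring position: the first is secured because the internal oxirane carbon is secondary, hindered by the adjacent aryloxy-bearing benzylic carbon and inductively deactivated, and the second because the two carbons ortho to the ether oxygen are exchanged by rotation about the C4–aryl bond, so either gives the same C6-linked chroman. High dilution and low temperature should keep the free ring A positions of units 1–3 and the interflavan bonds out of play.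

Step 18
Reactants: 20 protected tetramer
Product: 21 hexadeca-O-benzyl tetramer with four free 3-OH
Conditions: TBAF, THF, rt to 50 °C
Reagents that add atoms: none
Why: Fluoride-driven cleavage of the three secondary silyl ethers, with warming for the two flanked by 4-aryl groups, leaves benzyl ethers and the skeleton untouched.

Step 19
Reactants: 21 hexadeca-O-benzyl tetramer
Product: 22 epicatechin-(4β→6)-epicatechin-(4β→8)-epicatechin-(4β→6)-epicatechin (target)
Conditions: H2 (1 atm), Pd(OH)2/C, THF/MeOH/H2O, rt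
Reagents that add atoms: none
Why: Catalytic hydrogenolysis removes all sixteen O-benzyl groups as toluene, while the ring C aryl alkyl ethers and the diarylmethine interflavan bonds are expected to persist under these mild conditions.

**Compound list**

1 | (−)-epicatechin, (2R,3R)-2-(3,4-dihydroxyphenyl)chromane-3,5,7-triol | O[C@@H]1Cc2c(O)cc(O)cc2O[C@@H]1c1ccc(O)c(O)c1 | starting material

2 | 5,7,3',4'-tetra-O-benzyl-(−)-epicatechin (3-OH free) | C(c9ccccc9)Oc1cc(OCc9ccccc9)c2c(c1)O[C@H](c3ccc(OCc9ccccc9)c(OCc9ccccc9)c3)[C@H](O)C2 | intermediate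

3 | 5,7,3',4'-tetra-O-benzyl-4β-(2-ethoxyethoxy)epicatechin (2,3-cis, 3,4-trans) | C(c9ccccc9)Oc1cc(OCc9ccccc9)c2c(c1)O[C@H](c3ccc(OCc9ccccc9)c(OCc9ccccc9)c3)[C@H](O)[C@H]2OCCOCC | intermediate

4 | 5,7,3',4'-tetra-O-benzyl-3-O-TBS-4β-(2-ethoxyethoxy)epicatechin | C(c9ccccc9)Oc1cc(OCc9ccccc9)c2c(c1)O[C@H](c3ccc(OCc9ccccc9)c(OCc9ccccc9)c3)[C@H](O[Si](C)(C)C(C)(C)C)[C@H]2OCCOCC | intermediate

5 | phloroglucinol (benzene-1,3,5-triol) | Oc1cc(O)cc(O)c1 | starting material

6 | 5,7,3',4'-tetra-O-benzyl-3-O-TBS-4β-(2,4,6-trihydroxyphenyl)epicatechin | C(c9ccccc9)Oc1cc(OCc9ccccc9)c2c(c1)O[C@H](c3ccc(OCc9ccccc9)c(OCc9ccccc9)c3)[C@H](O[Si](C)(C)C(C)(C)C)[C@H]2c4c(O)cc(O)cc4O | intermediate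

7 | 5,7,3',4'-tetra-O-benzyl-3-O-TBS-4β-[2,6-dihydroxy-4-(pivaloyloxy)phenyl]epicatechin | C(c9ccccc9)Oc1cc(OCc9ccccc9)c2c(c1)O[C@H](c3ccc(OCc9ccccc9)c(OCc9ccccc9)c3)[C@H](O[Si](C)(C)C(C)(C)C)[C@H]2c4c(O)cc(OC(=O)C(C)(C)C)cc4O | intermediate

8 | 5,7,3',4'-tetra-O-benzyl-3-O-TBS-4β-[2,6-bis(benzyloxy)-4-(pivaloyloxy)phenyl]epicatechin | C(c9ccccc9)Oc1cc(OCc9ccccc9)c2c(c1)O[C@H](c3ccc(OCc9ccccc9)c(OCc9ccccc9)c3)[C@H](O[Si](C)(C)C(C)(C)C)[C@H]2c4c(OCc9ccccc9)cc(OC(=O)C(C)(C)C)cc4OCc9ccccc9 | intermediate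

9 | 5,7,3',4'-tetra-O-benzyl-3-O-TBS-4β-[2,6-bis(benzyloxy)-4-hydroxyphenyl]epicatechin | C(c9ccccc9)Oc1cc(OCc9ccccc9)c2c(c1)O[C@H](c3ccc(OCc9ccccc9)c(OCc9ccccc9)c3)[C@H](O[Si](C)(C)C(C)(C)C)[C@H]2c4c(OCc9ccccc9)cc(O)cc4OCc9ccccc9 | intermediate

10 | 3,4-bis(benzyloxy)benzaldehyde | O=Cc1ccc(OCc2ccccc2)c(OCc2ccccc2)c1 | starting material

11 | rac-1-[3,4-bis(benzyloxy)phenyl]prop-2-en-1-ol | C=CC(O)c1ccc(OCc2ccccc2)c(OCc2ccccc2)c1 | intermediate

12 | (S)-[3,4-bis(benzyloxy)phenyl][(2R)-oxiran-2-yl]methanol (erythro) | O[C@@H](c1ccc(OCc2ccccc2)c(OCc2ccccc2)c1)[C@H]1CO1 | intermediate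

13 | 5,7,3',4'-tetra-O-benzyl-3-O-TBS-4β-{2,6-bis(benzyloxy)-4-[(R)-[3,4-bis(benzyloxy)phenyl][(2R)-oxiran-2-yl]methoxy]phenyl}epicatechin | C(c9ccccc9)Oc1cc(OCc9ccccc9)c2c(c1)O[C@H](c3ccc(OCc9ccccc9)c(OCc9ccccc9)c3)[C@H](O[Si](C)(C)C(C)(C)C)[C@H]2c4c(OCc9ccccc9)cc(O[C@H](c3ccc(OCc9ccccc9)c(OCc9ccccc9)c3)[C@H]5CO5)cc4OCc9ccccc9 | intermediate

14 | [5,7,3',4'-tetra-O-benzyl-3-O-TBS-epicatechin]-(4β→6)-[5,7,3',4'-tetra-O-benzylepicatechin], lower 3-OH free | C(c9ccccc9)Oc1cc(OCc9ccccc9)c2c(c1)O[C@H](c3ccc(OCc9ccccc9)c(OCc9ccccc9)c3)[C@H](O[Si](C)(C)C(C)(C)C)[C@H]2c4c(OCc9ccccc9)cc5c(c4OCc9ccccc9)C[C@@H](O)[C@@H](c3ccc(OCc9ccccc9)c(OCc9ccccc9)c3)O5 | intermediate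

15 | [5,7,3',4'-tetra-O-benzyl-3-O-TBS-epicatechin]-(4β→6)-[5,7,3',4'-tetra-O-benzyl-3-O-TBS-epicatechin] | C(c9ccccc9)Oc1cc(OCc9ccccc9)c2c(c1)O[C@H](c3ccc(OCc9ccccc9)c(OCc9ccccc9)c3)[C@H](O[Si](C)(C)C(C)(C)C)[C@H]2c4c(OCc9ccccc9)cc5c(c4OCc9ccccc9)C[C@@H](O[Si](C)(C)C(C)(C)C)[C@@H](c3ccc(OCc9ccccc9)c(OCc9ccccc9)c3)O5 | intermediate

16 | dimer 15 bearing 4β-(2-ethoxyethoxy) on the lower unit (3,4-trans) | C(c9ccccc9)Oc1cc(OCc9ccccc9)c2c(c1)O[C@H](c3ccc(OCc9ccccc9)c(OCc9ccccc9)c3)[C@H](O[Si](C)(C)C(C)(C)C)[C@H]2c4c(OCc9ccccc9)cc5c(c4OCc9ccccc9)[C@H](OCCOCC)[C@@H](O[Si](C)(C)C(C)(C)C)[C@@H](c3ccc(OCc9ccccc9)c(OCc9ccccc9)c3)O5 | intermediate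

17 | unit 1–(4β→6)–unit 2–(4β→8)–unit 3 trimer, each unit 5,7,3',4'-tetra-O-benzyl-3-O-TBS, unit 3 bearing 4β-[2,6-bis(benzyloxy)-4-(pivaloyloxy)phenyl] | C(c9ccccc9)Oc1cc(OCc9ccccc9)c2c(c1)O[C@H](c3ccc(OCc9ccccc9)c(OCc9ccccc9)c3)[C@H](O[Si](C)(C)C(C)(C)C)[C@H]2c4c(OCc9ccccc9)cc5c(c4OCc9ccccc9)[C@H](c6c(OCc9ccccc9)cc(OCc9ccccc9)c7c6O[C@H](c3ccc(OCc9ccccc9)c(OCc9ccccc9)c3)[C@H](O[Si](C)(C)C(C)(C)C)[C@H]7c8c(OCc9ccccc9)cc(OC(=O)C(C)(C)C)cc8OCc9ccccc9)[C@@H](O[Si](C)(C)C(C)(C)C)[C@@H](c3ccc(OCc9ccccc9)c(OCc9ccccc9)c3)O5 | intermediate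

18 | trimer 17 with the pendant ring as 2,6-bis(benzyloxy)-4-hydroxyphenyl | C(c9ccccc9)Oc1cc(OCc9ccccc9)c2c(c1)O[C@H](c3ccc(OCc9ccccc9)c(OCc9ccccc9)c3)[C@H](O[Si](C)(C)C(C)(C)C)[C@H]2c4c(OCc9ccccc9)cc5c(c4OCc9ccccc9)[C@H](c6c(OCc9ccccc9)cc(OCc9ccccc9)c7c6O[C@H](c3ccc(OCc9ccccc9)c(OCc9ccccc9)c3)[C@H](O[Si](C)(C)C(C)(C)C)[C@H]7c8c(OCc9ccccc9)cc(O)cc8OCc9ccccc9)[C@@H](O[Si](C)(C)C(C)(C)C)[C@@H](c3ccc(OCc9ccccc9)c(OCc9ccccc9)c3)O5 | intermediate

19 | trimer 18 whose pendant aryl 4-oxygen carries (R)-[3,4-bis(benzyloxy)phenyl][(2R)-oxiran-2-yl]methyl | C(c9ccccc9)Oc1cc(OCc9ccccc9)c2c(c1)O[C@H](c3ccc(OCc9ccccc9)c(OCc9ccccc9)c3)[C@H](O[Si](C)(C)C(C)(C)C)[C@H]2c4c(OCc9ccccc9)cc5c(c4OCc9ccccc9)[C@H](c6c(OCc9ccccc9)cc(OCc9ccccc9)c7c6O[C@H](c3ccc(OCc9ccccc9)c(OCc9ccccc9)c3)[C@H](O[Si](C)(C)C(C)(C)C)[C@H]7c8c(OCc9ccccc9)cc(O[C@H](c3ccc(OCc9ccccc9)c(OCc9ccccc9)c3)[C@H]1CO1)cc8OCc9ccccc9)[C@@H](O[Si](C)(C)C(C)(C)C)[C@@H](c3ccc(OCc9ccccc9)c(OCc9ccccc9)c3)O5 | intermediate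

20 | hexadeca-O-benzyl tetramer (4β→6, 4β→8, 4β→6), 3-O-TBS on units 1–3, 3-OH free on unit 4 | C(c9ccccc9)Oc1cc(OCc9ccccc9)c2c(c1)O[C@H](c3ccc(OCc9ccccc9)c(OCc9ccccc9)c3)[C@H](O[Si](C)(C)C(C)(C)C)[C@H]2c4c(OCc9ccccc9)cc5c(c4OCc9ccccc9)[C@H](c6c(OCc9ccccc9)cc(OCc9ccccc9)c7c6O[C@H](c3ccc(OCc9ccccc9)c(OCc9ccccc9)c3)[C@H](O[Si](C)(C)C(C)(C)C)[C@H]7c8c(OCc9ccccc9)cc1c(c8OCc9ccccc9)C[C@@H](O)[C@@H](c3ccc(OCc9ccccc9)c(OCc9ccccc9)c3)O1)[C@@H](O[Si](C)(C)C(C)(C)C)[C@@H](c3ccc(OCc9ccccc9)c(OCc9ccccc9)c3)O5 | intermediate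

21 | hexadeca-O-benzyl tetramer with four free 3-OH | C(c9ccccc9)Oc1cc(OCc9ccccc9)c2c(c1)O[C@H](c3ccc(OCc9ccccc9)c(OCc9ccccc9)c3)[C@H](O)[C@H]2c4c(OCc9ccccc9)cc5c(c4OCc9ccccc9)[C@H](c6c(OCc9ccccc9)cc(OCc9ccccc9)c7c6O[C@H](c3ccc(OCc9ccccc9)c(OCc9ccccc9)c3)[C@H](O)[C@H]7c8c(OCc9ccccc9)cc1c(c8OCc9ccccc9)C[C@@H](O)[C@@H](c3ccc(OCc9ccccc9)c(OCc9ccccc9)c3)O1)[C@@H](O)[C@@H](c3ccc(OCc9ccccc9)c(OCc9ccccc9)c3)O5 | intermediate

22 | epicatechin-(4β→6)-epicatechin-(4β→8)-epicatechin-(4β→6)-epicatechin | Oc1cc(O)c2c(c1)O[C@H](c1ccc(O)c(O)c1)[C@H](O)[C@H]2c1c(O)cc2c(c1O)[C@H](c1c(O)cc(O)c3c1O[C@H](c1ccc(O)c(O)c1)[C@H](O)[C@H]3c1c(O)cc3c(c1O)C[C@@H](O)[C@@H](c1ccc(O)c(O)c1)O3)[C@@H](O)[C@@H](c1ccc(O)c(O)c1)O2 | target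

**Count and risks**

Total: 19 steps. Longest linear sequence: 17 steps (steps 1–7 and 10–19); steps 8–9 form the side branch to 12.

Most likely to fail:

1. Step 17. With three interflavan bonds and four free ring A positions in 19, the Lewis acid may trigger intermolecular arylation of the oxirane or acid-induced scission of an interflavan bond faster than the ring closure. The fallback closes ring C of unit 4 before the fragment union instead of after it. It sets out from 14 and 16: dimer 14, which already carries that ring from step 11, is used in excess in place of 8 and joined to 16 (TMSOTf, CH2Cl2, −78 °C) through C8 of its upper unit. This gives 20 directly, so the fallback comes back to the route at 20 and steps 15–17 drop out. The price is competing attack through C8 of the lower unit of 14, to be met by the excess of 14 and chromatography. No compound outside the list is made (F0).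

2. Step 13. Hydride abstraction at C4 of the lower unit of 15 may be slowed by the 5-benzyloxy group buttressed by the C6 substituent, so that over-oxidation, elimination of the cation or self-arylation through the free C8 positions may take over. The fallback raises the oxidation level of the ring-closing carbon so that no dimer has to be oxidised. It sets out from 13:
   - thiophenol and Et3N in MeOH/THF open the oxirane at CH2 to give the hydroxy sulfide F1;
   - TBSOTf and 2,6-lutidine give its silyl ether F2;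
   - mCPBA (1 equiv, −78 °C) gives the sulfoxide F3;
   - trifluoroacetic anhydride, then BF3·OEt2 if needed, generates the Pummerer thionium ion, which closes on the same ring carbon as in step 11 to give the 4-(phenylthio) dimer F4, with C4–C4a formed and a leaving group already on C4 (either C4 epimer serves);
   - thiophilic activation of F4 with AgOSO2CF3 in the presence of 8 (CH2Cl2, −40 °C) should then give 17, where the fallback comes back to the route.

3. Step 5. Discrimination between the para hydroxyl and the two ortho hydroxyls may be incomplete, giving mixtures of mono- and dipivalates. The fallback changes the arene nucleophile instead of differentiating the triol. It sets out from 4, which is coupled with commercial 3,5-bis(benzyloxy)phenol (TMSOTf, CH2Cl2/THF, −78 °C). Substitution para to the free hydroxyl gives 9 directly, the ortho isomer being removed by chromatography, so the fallback comes back to the route at 9. Pivaloylation of 9 (PivCl, pyridine) then supplies 8. No compound outside the list is made (F0).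

**Further compounds**

F1 | step 13 | hydroxy sulfide: 13 with the oxirane opened at CH2 by thiophenol, side chain –O–CH(Ar)–CH(OH)–CH2SPh, both carbon configurations unchanged | C(c9ccccc9)Oc1cc(OCc9ccccc9)c2c(c1)O[C@H](c3ccc(OCc9ccccc9)c(OCc9ccccc9)c3)[C@H](O[Si](C)(C)C(C)(C)C)[C@H]2c4c(OCc9ccccc9)cc(O[C@H](c3ccc(OCc9ccccc9)c(OCc9ccccc9)c3)[C@H](O)CSc5ccccc5)cc4OCc9ccccc9

F2 | step 13 | O-TBS ether of F1 | C(c9ccccc9)Oc1cc(OCc9ccccc9)c2c(c1)O[C@H](c3ccc(OCc9ccccc9)c(OCc9ccccc9)c3)[C@H](O[Si](C)(C)C(C)(C)C)[C@H]2c4c(OCc9ccccc9)cc(O[C@H](c3ccc(OCc9ccccc9)c(OCc9ccccc9)c3)[C@H](O[Si](C)(C)C(C)(C)C)CSc5ccccc5)cc4OCc9ccccc9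

F3 | step 13 | sulfoxide of F2 (mixture at sulfur) | C(c9ccccc9)Oc1cc(OCc9ccccc9)c2c(c1)O[C@H](c3ccc(OCc9ccccc9)c(OCc9ccccc9)c3)[C@H](O[Si](C)(C)C(C)(C)C)[C@H]2c4c(OCc9ccccc9)cc(O[C@H](c3ccc(OCc9ccccc9)c(OCc9ccccc9)c3)[C@H](O[Si](C)(C)C(C)(C)C)CS(=O)c5ccccc5)cc4OCc9ccccc9

F4 | step 13 | dimer 15 bearing a phenylthio group at C4 of the lower unit (C4 epimers) | C(c9ccccc9)Oc1cc(OCc9ccccc9)c2c(c1)O[C@H](c3ccc(OCc9ccccc9)c(OCc9ccccc9)c3)[C@H](O[Si](C)(C)C(C)(C)C)[C@H]2c4c(OCc9ccccc9)cc5c(c4OCc9ccccc9)C(Sc6ccccc6)[C@@H](O[Si](C)(C)C(C)(C)C)[C@@H](c3ccc(OCc9ccccc9)c(OCc9ccccc9)c3)O5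

F0 | step 17 | none | none

F0 | step 5 | none | none
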